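Millimolar of catalyst charged is the unit I count in at this bench. The flasks:

| flask | starting material | coupling partner | free catalyst | time |
|---|---|---|---|---|
| theta | 50.0 mM | 150 mM | 2.50 mM |  |
| beta | 30.0 mM | 130 mM | 2.50 mM |  |
| delta | 50.0 mM | 220 mM | 2.50 mM |  |
| gamma | 25.0 mM | 150 mM | 2.50 mM |  |
| zeta | 25.0 mM | 150 mM | 0.830 mM | 8.1 min |

| run | time / min | [starting material] / mM |
|---|---|---|
| theta run | 1.2 | 42.6 |
| theta run | 2.3 | 38.2 |
| theta run | 3.5 | 34.1 |
| theta run | 4.6 | 30.8 |
| theta run | 5.8 | 28.2 |
| theta run | 6.9 | 26.1 |
| theta run | 8.1 | 24.0 |
| beta run | 1.2 | 25.6 |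
| beta run | 2.3 | 22.8 |
| beta run | 3.5 | 20.4 |
| beta run | 4.6 | 18.5 |
| beta run | 5.8 | 17.1 |
| beta run | 6.9 | 16.0 |
| beta run | 8.1 | 14.7 |
| delta run | 1.2 | 41.0 |
| delta run | 2.3 | 34.5 |
| delta run | 3.5 | 29.2 |
| delta run | 4.6 | 25.3 |
| delta run | 5.8 | 21.9 |
| delta run | 6.9 | 19.0 |
| delta run | 8.1 | 16.8 |
| gamma run | 1.2 | 20.9 |
| gamma run | 2.3 | 18.1 |
| gamma run | 3.5 | 15.6 |
| gamma run | 4.6 | 14.3 |
| gamma run | 5.8 | 13.0 |
| gamma run | 6.9 | 11.7 |
| gamma run | 8.1 | 11.1 |

(each reading ± 0.3 mM)

- Overall: starting material + coupling partner -> product, with free catalyst as catalyst.
- Constant volume, constant temperature.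
- A reading of a species includes what of it is bound.
- An order is taken over about fifteen percent of the charge, up and down.

1. how the opening rate goes with [coupling partner] round the charge of the theta run: the exponent of the rate at two percent of starting material gone to product
2. how the opening rate goes with [starting material] round the charge of the theta run: the exponent of the rate at two percent of starting material gone to product (one fixed amount of product, the same in the runs compared)
3. the beta run starts with 20.0 mM less of starting material and of coupling partner than the theta run, and with no product. Compared where both hold the same amount of starting material, once fifteen percent of what the beta run was charged with has turned into product, is the beta run faster, slower or alike (within a tenth)?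
4. starting material in the zeta run at 8.1 min, as a share of the starting material charged

To whoever takes over: the zeta run holds the starting material and coupling partner of the gamma run, with a third of its catalyst. Add nothing to it. My reckoning rests on those two charges staying equal.

I work with what is left. I call λ the log-left per millimolar of catalyst. Here A is the starting material charged, S the reading at the time asked (8.1 min) and C the catalyst charged:

λ = ln(A/S)/C = ln(25.0 mM/11.1 mM)/2.50 mM = 0.325 mM⁻¹ (gamma run)

λ = ln(50.0 mM/24.0 mM)/2.50 mM = 0.294 mM⁻¹ (theta run)

A pseudo-first-order flask has one λ for both charges at equal partner and catalyst, but the gamma run reads more than the theta run.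

For the zeta run I carry the gamma value over:

ln(A/S) = 0.325 mM⁻¹ × 0.830 mM = 0.270

S/A = exp(−0.270) = 76.4 %

So I expect about 19.1 mM of starting material when you come.

For the zeta run the forecast gives 74 %, a little below my figure. It also gives orders of 0.9 in coupling partner and 0.8 in starting material, and calls the beta run faster. On the fall in rate it says: “That points to catalyst decay.”

The flask gives orders of 0.84 in coupling partner and 0.64 in starting material. The beta run is faster, and the zeta run holds 69.5 % of its starting material at 8.1 min.

    free catalyst + coupling partner ⇌ catalyst-reagent complex, settled at all times (3.110 M⁻¹)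
    catalyst-reagent complex + starting material → product + free catalyst (274.8 M⁻¹ min⁻¹)
    2 free catalyst → 2 spent catalyst (124.2 M⁻¹ min⁻¹)
    free catalyst + starting material ⇌ idle catalyst-substrate complex, settled at all times (20.40 M⁻¹)

The zeta run's λ is 0.439 mM⁻¹, more than the gamma run's 0.325 mM⁻¹. The pair loss of free catalyst and its parking as idle catalyst-substrate complex act together on what the zeta run has left. The pair loss goes with the square of free catalyst, so at these equal charges of starting material and partner its first half-life by this step alone in the zeta run is 3.01 times the gamma run's. Without the pair loss the zeta run stands at 64.1 %, a λ of 0.536 mM⁻¹, and without the parking at 65.5 %, a λ of 0.510 mM⁻¹.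

The numbers in the tables stem from a simulated flask from invented constants, and the scatter is random.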